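**Retrosynthetic overview**
- The target is a cis-2-aryl-3-hydroxymethyl-2,3-dihydrobenzofuran carried on an exo,exo-diaryl furo[3,4-c]furan. The two phenols are unmasked last, and the CH2OH comes from an ester.
- The dihydrofuran ring of the benzofuran (C2–C3 bond) is closed by rhodium-carbene insertion into the benzylic C–H of an aryl benzyl ether. The carbene carbon is attached beforehand by palladium coupling of the aryl iodide with methyl diazoacetate.
- The strategy rests on the cis-fused furofuran (C1, O2, C3, C3a, C4, O5, C6, C6a): the bridgehead bond C3a–C6a lies next to the benzylic ether bond O5–C4. Both are made in one pot from an epoxy cinnamyl ether, by radical C–C closure and then polar C–O closure.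
- The precursor comes from a Sharpless-resolved epoxy alcohol (5-iodovanillin, vanillin, vinylmagnesium bromide) and a sinapyl bromide (syringaldehyde).
- Ring order: oxolane C1–O2–C3–C3a–C6a, then oxolane C3a–C4–O5–C6–C6a, then the dihydrofuran ring of the benzofuran.

Key step: step 11

Remarks on the chemistry:
- TIPS = triisopropylsilyl. Ar1 = 3-iodo-5-methoxy-4-{[3-methoxy-4-(TIPS-oxy)phenyl]methoxy}phenyl. Ar2 = 3,5-dimethoxy-4-(TIPS-oxy)phenyl.
- The arene on C1 carries its iodine and its benzyl ether from the start (5-iodovanillin), so only carbene chemistry, reduction and desilylation follow the key step. Both phenols are TIPS ethers.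
- Methyl diazoacetate is assumed not to be purchased and is made in step 12.

**Step 1**
Reactants: 1 vanillin
Product: 2 3-methoxy-4-(TIPS-oxy)benzaldehyde
Conditions: TIPSCl, imidazole, DMF, rt
Reagents that add atoms: triisopropylsilyl chloride, CC(C)[Si](Cl)(C(C)C)C(C)C
Why: Silyl ether formation on the phenol is routine, and the bulky TIPS ether should survive the hydride, Grignard, titanium, palladium and rhodium steps until the final fluoride treatment.

**Step 2**
Reactants: 2 3-methoxy-4-(TIPS-oxy)benzaldehyde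
Product: 3 [3-methoxy-4-(TIPS-oxy)phenyl]methanol
Conditions: NaBH4, MeOH, 0 °C
Reagents that add atoms: none
Why: Borohydride reduction of the aldehyde to the benzylic alcohol is chemoselective and leaves the aryl silyl ether untouched at 0 °C.

**Step 3**
Reactants: 3 [3-methoxy-4-(TIPS-oxy)phenyl]methanol; 4 5-iodovanillin (4-hydroxy-3-iodo-5-methoxybenzaldehyde)
Product: 5 Ar1-carbaldehyde (3-iodo-5-methoxy-4-{[3-methoxy-4-(TIPS-oxy)phenyl]methoxy}benzaldehyde)
Conditions: PPh3, diisopropyl azodicarboxylate, THF, 0 °C → rt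
Reagents that add atoms: none
Why: Mitsunobu etherification suits this pair because 5-iodovanillin is an acidic phenol (para-formyl, ortho-iodo) and 3 is an unhindered primary benzylic alcohol, and it avoids handling a labile electron-rich benzyl bromide.

**Step 4**
Reactants: 5 Ar1-carbaldehyde; 6 vinylmagnesium bromide
Product: 7 racemic 1-Ar1-prop-2-en-1-ol
Conditions: THF, −78 → 0 °C; aq. NH4Cl
Reagents that add atoms: none
Why: Grignard 1,2-addition to the aldehyde at −78 °C is much faster than iodine–magnesium exchange at the aryl iodide and gives the racemic secondary allylic alcohol needed for resolution.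

**Step 5**
Reactants: 7 racemic 1-Ar1-prop-2-en-1-ol
Product: 8 (R)-Ar1[(2S)-oxiran-2-yl]methanol (erythro epoxy alcohol)
Conditions: Ti(OiPr)4 (0.2 equiv), D-(−)-diisopropyl tartrate (0.25 equiv), t-BuOOH (0.45 equiv), 4 Å MS, CH2Cl2, −20 °C
Reagents that add atoms: tert-butyl hydroperoxide, CC(C)(C)OO
Why: Sharpless kinetic resolution (titanium–tartrate asymmetric epoxidation): with D-(−)-tartrate the (S)-alcohol should be epoxidised far faster than its antipode, erythro to the hydroxyl, so the carbinol centre is selected by the resolution (its descriptor becomes R only because oxiranyl outranks aryl) and the catalyst-set oxirane centre is erased again in step 11.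

**Step 6**
Reactants: 9 syringaldehyde
Product: 10 3,5-dimethoxy-4-(TIPS-oxy)benzaldehyde
Conditions: TIPSOTf, 2,6-lutidine, CH2Cl2, 0 °C → rt
Reagents that add atoms: triisopropylsilyl trifluoromethanesulfonate, CC(C)[Si](OS(=O)(=O)C(F)(F)F)(C(C)C)C(C)C
Why: Silylation of the hindered 2,6-dimethoxyphenol calls for the silyl triflate, and TIPS is chosen so that the ether resists the alkoxide of step 10 and the benzylic ionisation of step 11.

**Step 7**
Reactants: 10 3,5-dimethoxy-4-(TIPS-oxy)benzaldehyde; 11 triethyl phosphonoacetate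
Product: 12 ethyl (E)-3-Ar2-prop-2-enoate
Conditions: NaH, THF, 0 °C → rt
Reagents that add atoms: none
Why: Horner–Wadsworth–Emmons olefination of an aromatic aldehyde with a stabilised phosphonate anion gives the E-cinnamate reliably.

**Step 8**
Reactants: 12 ethyl (E)-3-Ar2-prop-2-enoate
Product: 13 (E)-3-Ar2-prop-2-en-1-ol
Conditions: i-Bu2AlH (2.2 equiv), CH2Cl2, −78 °C; Rochelle salt
Reagents that add atoms: none
Why: i-Bu2AlH reduces the conjugated ester 1,2 to the allylic alcohol at low temperature without touching the alkene or the silyl ether.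

**Step 9**
Reactants: 13 (E)-3-Ar2-prop-2-en-1-ol
Product: 14 (E)-3-Ar2-prop-2-en-1-yl bromide
Conditions: PBr3 (0.4 equiv), Et2O, 0 °C; used crude
Reagents that add atoms: phosphorus tribromide, BrP(Br)Br
Why: Bromination of the primary allylic alcohol with PBr3 proceeds by SN2 with retention of the E geometry, and the electron-rich cinnamyl bromide is used at once because it ionises easily.

**Step 10**
Reactants: 8 (R)-Ar1[(2S)-oxiran-2-yl]methanol; 14 (E)-3-Ar2-prop-2-en-1-yl bromide
Product: 15 (2S)-2-[(R)-Ar1{[(2E)-3-Ar2-prop-2-en-1-yl]oxy}methyl]oxirane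
Conditions: NaH, THF, 0 °C; then 14, Bu4NI (cat.), 0 °C → rt
Reagents that add atoms: none
Why: Williamson etherification: the sodium alkoxide of 8 attacks the primary allylic bromide by SN2 (iodide catalysis), which in THF at 0 °C should outrun Payne migration of the oxirane, and the carbinol centre is not touched.

**Step 11**
Reactants: 15 (2S)-2-[(R)-Ar1{[(2E)-3-Ar2-prop-2-en-1-yl]oxy}methyl]oxirane
Product: 18 (1S,3aR,4S,6aR)-1-Ar1-4-Ar2-tetrahydro-1H,3H-furo[3,4-c]furan, via benzylic titanium oxolane 16 (not isolated), via benzylic iodide 17 (not isolated)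
Conditions: Cp2TiCl2 (2.5 equiv), Zn dust, THF, rt, green solution added slowly to 15 (0.02 M); then I2 (1.5 equiv), rt
Reagents that add atoms: none
Why: Cp2TiCl (trivalent titanium) transfers one electron to the oxirane, which opens to the secondary radical at C6a with its oxygen held as a titanium alkoxide on C6 (the oxirane stereocentre is erased), and this radical adds 5-exo-trig to the styrenyl double bond to form C3a–C6a and close the first oxolane (C1–O2–C3–C3a–C6a). The benzylic radical at C4 is intercepted by a second Cp2TiCl as the benzyltitanium 16, iodine turns it into the benzylic iodide 17, and the C6 alkoxide displaces iodide 5-exo-tet (through the cation that the para-silyloxy aryl group stabilises) to form O5–C4 and close the second oxolane (C3a–C4–O5–C6–C6a). The closest known reaction type is the titanocene chloride radical cyclisation of 2,3-epoxy ethers of cinnamyl alcohols with iodine-induced closure to 2,6-diaryl furofurans. C6a is set trans to the C1 aryl group because that group lies pseudo-equatorial in the chair-like 5-exo transition state, C3a is set cis to the C6 arm by the 1,5-cis preference of such closures (hence the cis ring fusion), and C4 places its aryl group on the convex face when the tethered oxygen closes onto the planar benzylic centre. The step needs 5-exo over 6-endo attack, cyclisation faster than reduction of the first radical (which would end in deoxygenation) and relay of all three new centres from C1; the aryl-terminated alkene, slow addition of Cp2TiCl to dilute 15 and the single (R)-carbinol centre secure these, and the aryl iodide and silyl ethers should be inert to this mild reductant.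

**Step 12**
Reactants: 19 glycine methyl ester hydrochloride
Product: 20 methyl diazoacetate
Conditions: NaNO2, H2SO4 (cat.), H2O/CH2Cl2, −5 °C; used as a CH2Cl2 solution
Reagents that add atoms: sodium nitrite, [Na+].[O-]N=O
Why: Diazotisation of the α-amino ester with nitrous acid gives the acceptor-stabilised diazo ester, which is extracted into CH2Cl2 as it forms and is not concentrated.

**Step 13**
Reactants: 18 (1S,3aR,4S,6aR)-1-Ar1-4-Ar2-tetrahydro-1H,3H-furo[3,4-c]furan; 20 methyl diazoacetate
Product: 21 methyl 2-diazo-2-{3-methoxy-2-[(3-methoxy-4-(TIPS-oxy)phenyl)methoxy]-5-[(1S,3aR,4S,6aR)-4-Ar2-tetrahydro-1H,3H-furo[3,4-c]furan-1-yl]phenyl}acetate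
Conditions: Pd(PPh3)4 (5 mol %), Ag2CO3 (0.5 equiv), Et3N (1.3 equiv), toluene, rt
Reagents that add atoms: none
Why: Palladium-catalysed cross-coupling of an aryl iodide with the C–H bond of a diazoacetate (zerovalent palladium, silver carbonate, amine base) is known to give aryl diazoacetates at room temperature with the diazo group intact, and no other bond in 18 should react with zerovalent palladium.

**Step 14**
Reactants: 21 aryl diazoacetate
Product: 22 methyl (2S,3R)-7-methoxy-2-[3-methoxy-4-(TIPS-oxy)phenyl]-5-[(1S,3aR,4S,6aR)-4-Ar2-tetrahydro-1H,3H-furo[3,4-c]furan-1-yl]-2,3-dihydro-1-benzofuran-3-carboxylate (2,3-cis)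
Conditions: Rh2(R-PTTL)4 (2 mol %), toluene, 4 Å MS, −60 °C, slow addition of 21
Reagents that add atoms: none
Why: Intramolecular 1,5 C–H insertion of the rhodium carbene into the benzylic C–H next to the ether oxygen forms C2–C3 and closes the dihydrofuran ring; this phthalimido-tert-leucinate catalyst is known to give the kinetic cis 2-aryl-3-carboxylate, its (R) ligands are expected to set (2S,3R), and the distant furofuran centres should have no influence.

**Step 15**
Reactants: 22 cis ester
Product: 23 {(2S,3S)-7-methoxy-2-[3-methoxy-4-(TIPS-oxy)phenyl]-5-[(1S,3aR,4S,6aR)-4-Ar2-tetrahydro-1H,3H-furo[3,4-c]furan-1-yl]-2,3-dihydro-1-benzofuran-3-yl}methanol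
Conditions: LiAlH4, THF, −40 → 0 °C; Rochelle salt
Reagents that add atoms: none
Why: Hydride reduction of the ester at low temperature is faster than enolisation, so the cis relationship should be kept (C3 becomes S only through the priority change from CO2Me to CH2OH).

**Step 16**
Reactants: 23 bis-TIPS alcohol
Product: 24 CNP0126146.1, 4-[(1S,3aR,4S,6aR)-4-[(2S,3S)-2-(4-hydroxy-3-methoxyphenyl)-3-(hydroxymethyl)-7-methoxy-2,3-dihydro-1-benzofuran-5-yl]tetrahydro-1H,3H-furo[3,4-c]furan-1-yl]-2,6-dimethoxyphenol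
Conditions: Bu4NF (3 equiv), AcOH (3 equiv), THF, 0 °C → rt
Reagents that add atoms: none
Why: Fluoride cleavage of both aryl silyl ethers, buffered with acetic acid so that neither acid nor free phenoxide can epimerise C2 through a quinone methide, should give the target.

**Compound list**
1 | vanillin | COc1cc(C=O)ccc1O | starting material
2 | 3-methoxy-4-(TIPS-oxy)benzaldehyde | COc1cc(C=O)ccc1O[Si](C(C)C)(C(C)C)C(C)C | intermediate
3 | [3-methoxy-4-(TIPS-oxy)phenyl]methanol | COc1cc(CO)ccc1O[Si](C(C)C)(C(C)C)C(C)C | intermediate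
4 | 5-iodovanillin | COc1cc(C=O)cc(I)c1O | starting material
5 | 3-iodo-5-methoxy-4-{[3-methoxy-4-(TIPS-oxy)phenyl]methoxy}benzaldehyde | COc1cc(C=O)cc(I)c1OCc1ccc(O[Si](C(C)C)(C(C)C)C(C)C)c(OC)c1 | intermediate
6 | vinylmagnesium bromide | C=C[Mg]Br | starting material
7 | racemic 1-Ar1-prop-2-en-1-ol | COc1cc(cc(I)c1OCc1ccc(O[Si](C(C)C)(C(C)C)C(C)C)c(OC)c1)C(O)C=C | intermediate
8 | (R)-Ar1[(2S)-oxiran-2-yl]methanol | COc1cc(cc(I)c1OCc1ccc(O[Si](C(C)C)(C(C)C)C(C)C)c(OC)c1)[C@@H](O)[C@@H]1CO1 | intermediate
9 | syringaldehyde | COc1cc(C=O)cc(OC)c1O | starting material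
10 | 3,5-dimethoxy-4-(TIPS-oxy)benzaldehyde | COc1cc(C=O)cc(OC)c1O[Si](C(C)C)(C(C)C)C(C)C | intermediate
11 | triethyl phosphonoacetate | CCOC(=O)CP(=O)(OCC)OCC | starting material
12 | ethyl (E)-3-[3,5-dimethoxy-4-(TIPS-oxy)phenyl]prop-2-enoate | CCOC(=O)/C=C/c1cc(OC)c(O[Si](C(C)C)(C(C)C)C(C)C)c(OC)c1 | intermediate
13 | (E)-3-[3,5-dimethoxy-4-(TIPS-oxy)phenyl]prop-2-en-1-ol | OC/C=C/c1cc(OC)c(O[Si](C(C)C)(C(C)C)C(C)C)c(OC)c1 | intermediate
14 | (E)-3-[3,5-dimethoxy-4-(TIPS-oxy)phenyl]prop-2-en-1-yl bromide | BrC/C=C/c1cc(OC)c(O[Si](C(C)C)(C(C)C)C(C)C)c(OC)c1 | intermediate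
15 | (2S)-2-[(R)-Ar1{[(2E)-3-Ar2-prop-2-en-1-yl]oxy}methyl]oxirane (key-step precursor) | COc1cc(cc(I)c1OCc1ccc(O[Si](C(C)C)(C(C)C)C(C)C)c(OC)c1)[C@@H](OC/C=C/c1cc(OC)c(O[Si](C(C)C)(C(C)C)C(C)C)c(OC)c1)[C@@H]1CO1 | intermediate
16 | oxolane with Ar1 at C2 trans to the C3 CH2O–Ti(Cl)Cp2 arm, C4 cis to C3 and bearing CH(Ar2)–Ti(Cl)Cp2 (benzylic centre unassigned; Cp drawn σ-bonded) | COc1cc(cc(I)c1OCc1ccc(O[Si](C(C)C)(C(C)C)C(C)C)c(OC)c1)[C@H]1OC[C@H](C(c2cc(OC)c(O[Si](C(C)C)(C(C)C)C(C)C)c(OC)c2)[Ti](Cl)(C2C=CC=C2)C2C=CC=C2)[C@@H]1CO[Ti](Cl)(C1C=CC=C1)C1C=CC=C1 | intermediate (not isolated)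
17 | the same oxolane with CH(I)Ar2 at C4 (benzylic centre unassigned) and the titanium alkoxide at C6 | COc1cc(cc(I)c1OCc1ccc(O[Si](C(C)C)(C(C)C)C(C)C)c(OC)c1)[C@H]1OC[C@H](C(I)c2cc(OC)c(O[Si](C(C)C)(C(C)C)C(C)C)c(OC)c2)[C@@H]1CO[Ti](Cl)(C1C=CC=C1)C1C=CC=C1 | intermediate (not isolated)
18 | (1S,3aR,4S,6aR)-1-Ar1-4-Ar2-tetrahydro-1H,3H-furo[3,4-c]furan (key-step product) | COc1cc(cc(I)c1OCc1ccc(O[Si](C(C)C)(C(C)C)C(C)C)c(OC)c1)[C@H]1OC[C@H]2[C@@H]1CO[C@@H]2c1cc(OC)c(O[Si](C(C)C)(C(C)C)C(C)C)c(OC)c1 | intermediate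
19 | glycine methyl ester hydrochloride | COC(=O)C[NH3+].[Cl-] | starting material
20 | methyl diazoacetate | COC(=O)C=[N+]=[N-] | intermediate
21 | methyl 2-diazo-2-aryl acetate (iodine of 18 replaced by C(N2)CO2Me) | COc1cc(cc(C(=[N+]=[N-])C(=O)OC)c1OCc1ccc(O[Si](C(C)C)(C(C)C)C(C)C)c(OC)c1)[C@H]1OC[C@H]2[C@@H]1CO[C@@H]2c1cc(OC)c(O[Si](C(C)C)(C(C)C)C(C)C)c(OC)c1 | intermediate
22 | methyl (2S,3R)-cis-dihydrobenzofuran-3-carboxylate, bis-TIPS | COc1cc([C@H]2Oc3c(OC)cc([C@H]4OC[C@H]5[C@@H]4CO[C@@H]5c4cc(OC)c(O[Si](C(C)C)(C(C)C)C(C)C)c(OC)c4)cc3[C@H]2C(=O)OC)ccc1O[Si](C(C)C)(C(C)C)C(C)C | intermediate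
23 | (2S,3S)-cis-dihydrobenzofuran-3-ylmethanol, bis-TIPS | COc1cc([C@H]2Oc3c(OC)cc([C@H]4OC[C@H]5[C@@H]4CO[C@@H]5c4cc(OC)c(O[Si](C(C)C)(C(C)C)C(C)C)c(OC)c4)cc3[C@H]2CO)ccc1O[Si](C(C)C)(C(C)C)C(C)C | intermediate
24 | CNP0126146.1 | COc1cc([C@H]2Oc3c(OC)cc([C@H]4OC[C@H]5[C@@H]4CO[C@@H]5c4cc(OC)c(O)c(OC)c4)cc3[C@H]2CO)ccc1O | target

**Totals**
Total step count: 16.
Longest linear sequence: 11 steps (1, 2, 3, 4, 5, 10, 11, 13, 14, 15, 16).

**Steps most likely to fail**

Step 14 (carbene insertion). The catalyst may fail to tell the two faces of the carbene apart on this meta-substituted, electron-rich benzyl ether flanked by the 7-methoxy group. That would give both cis dihydrobenzofurans on the same furofuran, which would be hard to separate. The fallback adds a covalently bound auxiliary as a second control element; it sets out from 18 and comes back at 23. Compound 18 would be coupled under the conditions of step 13 with (3R)-4,4-dimethyl-2-oxooxolan-3-yl diazoacetate F3 (one step from (R)-pantolactone and succinimidyl diazoacetate) to give the pantolactonyl aryl diazoacetate F4. Insertion with Rh2(R-PTTL)4 (double stereodifferentiation; the auxiliary antipode that reinforces the catalyst is kept, (R) is drawn) should give the cis pantolactonyl ester F5, which also offers a handle for crystallisation. LiAlH4 then reduces F5 to 23 and releases the auxiliary as a triol.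

Step 13 (diazoacetate coupling). Oxidative addition and coupling at the hindered, electron-rich ortho-alkoxy aryl iodide may be slower than metal-induced decomposition of the diazo ester. The fallback separates carbon–carbon bond formation from diazo installation; it sets out from 18 and comes back at 21. Negishi-type coupling of 18 with the Reformatsky reagent BrZnCH2CO2Me (Pd(dba)2, P(t-Bu)3, THF, rt → 50 °C) should give the methyl arylacetate F2. Regitz diazo transfer (4-acetamidobenzenesulfonyl azide, DBU, MeCN, 0 °C) then gives 21.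

Step 11 (key cascade). The benzylic titanium or radical may be protonated or eliminated before iodine capture, or the para silyl group may be lost on ionisation, so that the second ring does not close cleanly. The fallback divides the cascade; it sets out from 15 and comes back at 18. The same Cp2TiCl cyclisation, quenched with aqueous NaH2PO4 instead of iodine (the reductive mode of this chemistry), should give the 2,3-trans-3,4-cis oxolane alcohol [(2S,3R,4R)-2-Ar1-4-(Ar2-methyl)oxolan-3-yl]methanol F1. The second ring is then closed with Pb(OAc)4 (benzene, CaCO3, 80 °C): the alkoxy radical abstracts the benzylic hydrogen by 1,5-transfer, the benzylic radical is oxidised, and the alcohol captures the same cation from the convex face.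

**Further compounds**
F1 | step 11 | [(2S,3R,4R)-2-Ar1-4-(Ar2-methyl)oxolan-3-yl]methanol | COc1cc(cc(I)c1OCc1ccc(O[Si](C(C)C)(C(C)C)C(C)C)c(OC)c1)[C@H]1OC[C@H](Cc2cc(OC)c(O[Si](C(C)C)(C(C)C)C(C)C)c(OC)c2)[C@@H]1CO
F2 | step 13 | methyl 2-aryl acetate (iodine of 18 replaced by CH2CO2Me) | COc1cc(cc(CC(=O)OC)c1OCc1ccc(O[Si](C(C)C)(C(C)C)C(C)C)c(OC)c1)[C@H]1OC[C@H]2[C@@H]1CO[C@@H]2c1cc(OC)c(O[Si](C(C)C)(C(C)C)C(C)C)c(OC)c1
F3 | step 14 | (3R)-4,4-dimethyl-2-oxooxolan-3-yl diazoacetate | CC1(C)COC(=O)[C@@H]1OC(=O)C=[N+]=[N-]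
F4 | step 14 | (3R)-4,4-dimethyl-2-oxooxolan-3-yl 2-diazo-2-aryl acetate (pantolactonyl analogue of 21) | COc1cc(cc(C(=[N+]=[N-])C(=O)O[C@H]2C(=O)OCC2(C)C)c1OCc1ccc(O[Si](C(C)C)(C(C)C)C(C)C)c(OC)c1)[C@H]1OC[C@H]2[C@@H]1CO[C@@H]2c1cc(OC)c(O[Si](C(C)C)(C(C)C)C(C)C)c(OC)c1
F5 | step 14 | (3R)-4,4-dimethyl-2-oxooxolan-3-yl (2S,3R)-cis-dihydrobenzofuran-3-carboxylate (pantolactonyl analogue of 22) | COc1cc([C@H]2Oc3c(OC)cc([C@H]4OC[C@H]5[C@@H]4CO[C@@H]5c4cc(OC)c(O[Si](C(C)C)(C(C)C)C(C)C)c(OC)c4)cc3[C@H]2C(=O)O[C@H]2C(=O)OCC2(C)C)ccc1O[Si](C(C)C)(C(C)C)C(C)C
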